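common to all: initiator 1 mol%

| flask | substrate | coupling partner | remark | time |
|---|---|---|---|---|
| oak | 0.15 M | 5 equiv | run made earlier |  |
| elm | 0.60 M | 5 equiv | run made earlier |  |
| flask | 0.30 M | 5.00 equiv |  | 15 d |

| run | time / d | substrate / % | target / % |
|---|---|---|---|
| oak | 1.25 | 1.8 | 82.4 |
| oak | 2.00 | 1.8 | 82.7 |
| oak | 3.00 | 0 | 83.0 |
| oak | 5.00 | 0 | 83.9 |
| oak | 8.00 | 0.8 | 83.5 |
| oak | 12.0 | 0.1 | 83.4 |
| oak | 20.0 | 0 | 83.3 |
| elm | 2.50 | 0 | 72.3 |
| elm | 5.00 | 0 | 72.4 |
| elm | 8.00 | 0.1 | 72.9 |
| elm | 10.0 | 0 | 72.6 |
| elm | 12.0 | 0.3 | 72.6 |
| elm | 15.0 | 0.9 | 72.1 |
| elm | 20.0 | 0 | 72.1 |

(readings scatter by 0.5 percentage points)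

- why nothing more happens at 15 d, or that something still does (all of the substrate has reacted / it is still moving / the coupling partner has run out first)
- share of the substrate used up at 15 d
- target at 15 d, in percent of the substrate charged

- percent here means substrate units held: one side product counts as two
- what was read earlier has a scatter of 0.5 percentage points, one standard deviation
- on the list of suspects stand: initiator -> 2 initiating radical; substrate + initiating radical -> capped initiator + first chain carrier; coupling partner + first chain carrier -> target + second chain carrier; substrate + second chain carrier -> by-product + first chain carrier; 2 second chain carrier -> ended chains; substrate + target -> side product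
- the reaction counts as stopped when no species that holds the substrate changes by six tenths of a point or more over the second half of the time

Late in the oak and elm runs nothing moves: substrate reads 0% and 0% at the last reading, and target holds near 83.4% in oak and 72.3% in elm. I expect the flask to end the same way, so the question is its yield p.

Time drops out if I divide the rate at which target grows by the rate at which substrate goes. At the start this gain is one. Then substrate + target → side product takes a share L·p of the chain's rate, which lowers target's growth by that share and raises substrate's loss by it. Averaging the gain between its start and end values makes L the share lost divided by the square of the yield: 0.239 in oak, where the gain sinks to 0.668, and 0.531 in elm.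

I take L to follow c(substrate)/√c(initiator). In elm that quantity is twice what it is in oak, and L is 2.23 times as large. The flask stands halfway on that scale, so I reckon 0.356 for its loss number L, a selectivity factor, the side rate over the chain rate at full yield, and that gives me 78.2%.

The forecast says all of the substrate has reacted, 100% and 78.3%, on this ground: “Yield falls with concentration because substrate + target (second order) competes with the chain”.

The flask gives all of the substrate has reacted, 100% and 78.5%.

    initiator → 2 initiating radical (k = 0.00140 h⁻¹)
    substrate + initiating radical → capped initiator + first chain carrier (k = 1.40 × 10⁵ M⁻¹ s⁻¹)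
    coupling partner + first chain carrier → target + second chain carrier (k = 4.60 × 10⁶ M⁻¹ h⁻¹)
    substrate + second chain carrier → by-product + first chain carrier (k = 26000 M⁻¹ s⁻¹)
    2 second chain carrier → ended chains (k = 2.70 × 10⁸ M⁻¹ s⁻¹)
    substrate + target → side product (k = 0.190 M⁻¹ h⁻¹)

At 0.129 d in the flask, substrate has a half-life of 0.15 d by the chain step, shorter than the 0.97 d of target by the side step. The flask's yield turns back into a loss number of 0.349, close to my 0.356. With 0.25 mol% of initiator, a quarter of the flask's, c(substrate)/√c(initiator) grows as from oak to elm, so L becomes 0.792 and the yield 65.8%; that neighbouring flask gives 65.5%.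

All runs were computed from invented constants; the scatter is artificial.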